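(The constants used here come from no measurement; no experiment stands behind them.)

**The bound.** It was impossible for starting material, target and over-reacted product to add up to anything but the charge, crystals counted in target. So two fractions of the charge per flask gave me the third, and I reckoned them in powers of ten.

all flasks: starting material 0.15 M; gas phase 14 mM (held); time 10 h

| charge | temperature |
|---|---|
| theta | 25 °C |
| zeta | 50 °C |
| epsilon | 75 °C |

    crystals ⇌ target, rate k1*(cs1 - [target]) while solid is left; crystals form when [target] > cs1 (cs1 = 1.9 mM, k1 = 0.0132 min⁻¹)
    starting material + dissolved gas → target (k2 = 0.0761 M⁻¹ min⁻¹, Ea2 = 50.0 kJ mol⁻¹)
    dissolved gas + target → over-reacted product (k3 = 0.0268 M⁻¹ min⁻¹, Ea3 = 52.0 kJ mol⁻¹)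
    gas phase ⇌ dissolved gas, rate k4*(csat - [dissolved gas]) (k4 = 1.79 min⁻¹, csat = 14 mM)
    (constants at 25 °C)

- for target the crystals are counted in
- as a solid, counted per litre of solution: crystals
- at the start none of the gas is dissolved
- at 25 °C the constants are as listed, elsewhere as the activation energies make them

1. which of these there is most of at the end, counted by the starting material in it, theta (over-reacted product / target / starting material)
2. which of these there is most of at the end, counted by the starting material in it, zeta (over-reacted product / target / starting material)
3. which of these there is most of at the end, counted by the starting material in it, epsilon (over-reacted product / target / starting material)
4. the largest of these amounts at the end, in percent of the starting material charged, theta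
5. the largest of these amounts at the end, in percent of the starting material charged, zeta
6. the largest of these amounts at the end, in percent of the starting material charged, epsilon

**Gas first.** Gas crossed over in about 0.559 min. In theta, the step to target alone needed 1.0 h to halve the dissolved gas. Because crossing was much faster than that drain, I held dissolved gas at saturation. Starting material then decayed as a pseudo-first-order species.

**Counting decades.** I counted the powers of ten by which starting material fell during the run. Theta gave 0.278, which left 52.7%. Warming raised the step to target by 0.678 decades in zeta and 1.26 in epsilon. That made 1.33 and 5.05 decades, leaving 4.73% and <0.001%.

**First link.** Next I placed dissolved target at its solubility, 1.27% of the charge. The over-reaction step rose by 1.31 decades in epsilon, to 0.00766 min⁻¹ at saturated gas. By my estimate, that floor lost 5.82% of the charge over the run in epsilon.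

**The reforged link.** That link was weak, since crystals grow only while dissolved target stands above solubility. Converted material therefore entered an excess with two exits, crystals and over-reaction. I called the toll the share taking the second exit: the over-reaction constant at saturated gas, divided by the sum of that constant and the crystal coefficient. In epsilon it was 0.367. Over-reacted product was then the toll on what passed through, plus the floor's loss. That gave 39.9% in epsilon, so target held 60.1%. The same reckoning gave zeta 13.1% over-reacted product and target 82.2%. I committed to starting material in theta and target in the other two.

**The forecast.** The forecast gave starting material at 53% in theta, target at 82% in zeta and target at 61% in epsilon, holding that “Over-reaction only hits dissolved target”, and my epsilon figure stood lower.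

**The flask.** The run gave starting material at 53.0% in theta, target at 82.4% in zeta and target at 60.9% in epsilon. In epsilon, the step to target ran while starting material lasted, 0.362% remaining at 5.00 h, when over-reacted product stood at 36.5%. It then crept to 39.1% at 10.0 h beside crystals of 60.1%. The neighbour flask, epsilon with 0.037 M of starting material, had the same toll 0.367 but a higher floor, and I reckoned 49.8% over-reacted product. That neighbour flask held 50.0%.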